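The readings are calculated for substances that don't exist; noise was put on by code.

- In a one-step world I counted one reagent per molecule of starting material, and 1.30 equiv covered the charge with room to spare. The names of the species told me to follow one molecule instead and look for forks.

- alpha: starting material 0.30 M (fed, over 5.0 min); second substrate 0.50 equiv; reagent 2.6 equiv; free catalyst 0.1 mol%; run made earlier
- flask: starting material 0.30 M (fed, over 5.0 min); second substrate 0.500 equiv; reagent 1.30 equiv; free catalyst 0.1 mol%; time 8.0 h

alpha run (percent of the starting material charged)

| time / min | starting material / % | target / % |
|---|---|---|
| 12.0 | 44.0 | 25.6 |
| 30.0 | 7.1 | 17.9 |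
| 60.0 | 0 | 7.4 |
| 90.0 | 0.4 | 3.8 |

(scatter of a reading: 0.5 percentage points)

- what was read earlier has a scatter of 0.5 percentage points, one standard deviation

- conversion of starting material at 8.0 h
- amount of target at 8.0 h, in percent of the starting material charged
- amount of over-reaction product at 8.0 h, in percent of the starting material charged

- I assumed the first fork took reagent before the starting material got it: each second substrate used one reagent. That left the reagent available to the starting material, 0.800 equiv.
- The second fork came at the target. A molecule that stopped there had cost one reagent, while one that went on to over-reaction product had cost two.
- Alpha did not read the over-reaction product, so I counted what was neither starting material nor target as that product. As a reading, this put 54.3% of the reacted molecules down the second branch at 12.0 min and 80.7% at 30.0 min, both with 2.6 equiv of reagent, so I carried neither share over to the flask.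
- An average molecule therefore cost between one reagent and two. I expected reagent to be the limiting reagent, and alpha's starting material had reached 0% by 60.0 min, well before 8.0 h, so I reckoned on the flask stopping by its budget and not by the clock.
- Dividing the budget by those two costs put the starting material reacted between 0.400 equiv and 0.800 equiv, and I committed to the count itself: target plus twice the over-reaction product should come to 0.800 equiv.
- The forecast, which was not my reckoning, gave 99.5%, 10% and 32%, and held that “The reagent budget sets the outcome”.
- The flask gave 65.5% conversion, 50.8% target and 14.6% over-reaction product, with c(reagent) at 0% of its charge at 8.00 h.

    starting material + free catalyst ⇌ catalyst intermediate A (K = 41.0 L mol⁻¹, k = 8.00 L mol⁻¹ s⁻¹)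
    reagent + catalyst intermediate A → free catalyst + target (k = 6.50 L mol⁻¹ s⁻¹)
    second substrate + free catalyst ⇌ catalyst intermediate B (K = 150 L mol⁻¹, k = 66.0 L mol⁻¹ s⁻¹)
    reagent + catalyst intermediate B → free catalyst + second product (k = 6.00 L mol⁻¹ s⁻¹)
    reagent + free catalyst + target → free catalyst + over-reaction product (k = 34.0 L² mol⁻² s⁻¹)

- Target plus twice the over-reaction product came to 0.800 equiv in this flask, against my budget of 0.800 equiv. The neighbour with 0.200 equiv of second substrate had a budget of 1.10 equiv, and its 51.0% target and 29.5% over-reaction product counted to 1.10 equiv.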